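## Retrosynthetic overview

1. Miyabenol A comes from its nona-O-benzyl ether 51 by global debenzylation in the last step.
2. The three C3–aryl bonds between the units (A–B, B–C, C–ring D) are cut as nickel-catalysed decarboxylative couplings of 2,3-dihydrobenzofuran-3-carboxylic acids with arylzinc reagents, run in the order A+B, AB+C, ABC+D; each new C3 centre is set trans to the existing C2 aryl group.
3. Each 2-aryl-2,3-dihydrobenzofuran unit comes from acid ring closure of a 1,3-diol made in the key step, an intermolecular Evans boron aldol reaction of an N-(arylacetyl)oxazolidinone with 4-(benzyloxy)benzaldehyde (C2–C3 bond; (R)-auxiliary for units A and C, (S)-auxiliary for unit B).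
4. The common arylacetic acid 11 comes from 1-bromo-3,5-dimethoxybenzene by formylation, ortho-selective debenzylation and one-carbon homologation; it is activated once as mixed anhydride 12, which serves both auxiliaries.
5. Ring order: the dihydrofuran rings of the (2R) and (2S) monomers are closed first (steps 13 and 17), the stilbene is put on unit A by a Heck reaction, then the units are joined A, B, C, ring D.

Notation: Ar = 4-(benzyloxy)phenyl, Bn = benzyl, MOM = methoxymethyl, TBS = tert-butyldimethylsilyl. Dihydrobenzofuran locants are O1, C2, C3, C3a, C4–C7, C7a. Unit A carries the styryl group at C4, unit B is the middle unit, unit C the third, ring D the terminal 3,5-dioxygenated phenyl ring. Read from the SMILES, the target is unit A (2R,3R), unit B (2S,3S), unit C (2R,3R), all 2,3-trans, E alkene.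

Assumption: 1-bromo-3,5-dimethoxybenzene, 4-(benzyloxy)benzaldehyde and both enantiomers of 4-benzyl-1,3-oxazolidin-2-one are bought; every other numbered compound is made.

## Route

### Common arylacetic acid and its mixed anhydride (steps 1–9)

Step 1
Reactants: 1 1-bromo-3,5-dimethoxybenzene
Product: 2 5-bromobenzene-1,3-diol
Conditions: BBr3 (2.5 equiv), CH2Cl2, −78 °C to rt; H2O
Reagents that add atoms: none
Why: Lewis-acid ether cleavage (BBr3 demethylation) frees both phenols so that benzyl ethers, which can be removed at the end beside a stilbene, replace the methyl ethers.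

Step 2
Reactants: 2 5-bromobenzene-1,3-diol
Product: 3 1,3-bis(benzyloxy)-5-bromobenzene
Conditions: BnBr (2.2 equiv), K2CO3, DMF, rt
Reagents that add atoms: benzyl bromide BrCc1ccccc1
Why: Williamson ether synthesis on both phenoxides; no stereocentre is involved.

Step 3
Reactants: 3 1,3-bis(benzyloxy)-5-bromobenzene
Product: 5 2,4-bis(benzyloxy)-6-bromobenzaldehyde, via aryl iminium chloride 4 (not isolated)
Conditions: POCl3, DMF, 90 °C; then ice-water
Reagents that add atoms: N,N-dimethylformamide CN(C)C=O; water O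
Why: Vilsmeier–Haack formylation goes para to one benzyloxy group and ortho to the other (next to bromine), as known for the dimethoxy analogue, the position between the two ethers being the minor, separable site.

Step 4
Reactants: 5 2,4-bis(benzyloxy)-6-bromobenzaldehyde
Product: 6 4-(benzyloxy)-2-bromo-6-hydroxybenzaldehyde
Conditions: MgBr2·OEt2 (3 equiv), toluene/Et2O, reflux; aq. HCl
Reagents that add atoms: none
Why: Chelation-controlled Lewis-acid debenzylation, in which magnesium held between the aldehyde oxygen and the ortho ether oxygen lets bromide remove only the ortho benzyl group.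

Step 5
Reactants: 6 4-(benzyloxy)-2-bromo-6-hydroxybenzaldehyde
Product: 7 4-(benzyloxy)-2-bromo-6-(methoxymethoxy)benzaldehyde
Conditions: MOMCl, iPr2NEt, CH2Cl2, 0 °C to rt
Reagents that add atoms: chloromethyl methyl ether COCCl
Why: O-alkylation (MOM protection) masks the ortho oxygen through the enolate chemistry and is removed later by the same acid that closes the ring.

Step 6
Reactants: 7 4-(benzyloxy)-2-bromo-6-(methoxymethoxy)benzaldehyde
Product: 8 5-(benzyloxy)-1-bromo-2-ethenyl-3-(methoxymethoxy)benzene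
Conditions: Ph3PCH3Br, KOtBu, THF, 0 °C to rt
Reagents that add atoms: methyltriphenylphosphonium bromide C[P+](c1ccccc1)(c1ccccc1)c1ccccc1.[Br-]
Why: Wittig methylenation of a non-enolisable aryl aldehyde.

Step 7
Reactants: 8 5-(benzyloxy)-1-bromo-2-ethenyl-3-(methoxymethoxy)benzene
Product: 10 2-[4-(benzyloxy)-2-bromo-6-(methoxymethoxy)phenyl]ethan-1-ol, via B-alkyl-9-BBN adduct 9 (not isolated)
Conditions: 9-BBN, THF, 0 to 60 °C; then NaOH, H2O2, 0 °C to rt
Reagents that add atoms: hydrogen peroxide OO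
Why: Anti-Markovnikov hydroboration–oxidation, with 9-BBN placing boron on the terminal carbon of the styrene.

Step 8
Reactants: 10 2-[4-(benzyloxy)-2-bromo-6-(methoxymethoxy)phenyl]ethan-1-ol
Product: 11 [4-(benzyloxy)-2-bromo-6-(methoxymethoxy)phenyl]acetic acid
Conditions: TEMPO (cat.), PhI(OAc)2 (2.5 equiv), MeCN/H2O, rt
Reagents that add atoms: water O
Why: TEMPO/PhI(OAc)2 oxidation in wet acetonitrile takes the primary alcohol through the aldehyde hydrate to the acid while MOM ether, benzyl ether and aryl bromide stay intact.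

Step 9
Reactants: 11 [4-(benzyloxy)-2-bromo-6-(methoxymethoxy)phenyl]acetic acid
Product: 12 [4-(benzyloxy)-2-bromo-6-(methoxymethoxy)phenyl]acetic pivalic anhydride
Conditions: PivCl (1.05 equiv), Et3N (1.1 equiv), THF, −20 °C, 1 h; Et3N·HCl filtered off under argon, filtrate concentrated cold; crude oil divided into two portions and used at once
Reagents that add atoms: pivaloyl chloride CC(C)(C)C(Cl)=O
Why: Acyl substitution at pivaloyl chloride by the triethylammonium carboxylate gives the mixed anhydride under non-acidic conditions that spare the MOM ether; one batch is made and shared between steps 10 and 14.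

### (2R) monomer for units A and C (steps 10–13)

Step 10
Reactants: 12 [4-(benzyloxy)-2-bromo-6-(methoxymethoxy)phenyl]acetic pivalic anhydride (first portion); 13 (R)-4-benzyl-1,3-oxazolidin-2-one
Product: 14 (R)-4-benzyl-3-{[4-(benzyloxy)-2-bromo-6-(methoxymethoxy)phenyl]acetyl}-1,3-oxazolidin-2-one
Conditions: 13, LiCl, Et3N, THF, −20 °C to rt
Reagents that add atoms: none
Why: N-acylation of the oxazolidinone (LiCl/Et3N protocol), the nitrogen attacking the arylacetyl carbonyl and not the shielded pivaloyl carbonyl; the auxiliary stereocentre is untouched.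

Step 11
Reactants: 14 (R)-N-(arylacetyl)oxazolidinone; 15 4-(benzyloxy)benzaldehyde
Product: 17 (4R)-4-benzyl-3-{(2R,3R)-2-[4-(benzyloxy)-2-bromo-6-(methoxymethoxy)phenyl]-3-[4-(benzyloxy)phenyl]-3-hydroxypropanoyl}-1,3-oxazolidin-2-one, via boron enolate 16 (not isolated)
Conditions: Bu2BOTf, iPr2NEt, CH2Cl2, −78 to 0 °C; then 15, −78 to 0 °C; pH 7 buffer, MeOH, H2O2
Reagents that add atoms: none
Why: Evans syn aldol reaction, in which the Z boron enolate adds through a Zimmerman–Traxler chair on the face away from the auxiliary benzyl group, so the (R)-auxiliary sets the α-carbon as R and the carbinol carbon as R.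

Step 12
Reactants: 17 (2R,3R) syn aldol adduct
Product: 18 (1R,2S)-2-[4-(benzyloxy)-2-bromo-6-(methoxymethoxy)phenyl]-1-[4-(benzyloxy)phenyl]propane-1,3-diol
Conditions: LiBH4, THF/MeOH, 0 °C
Reagents that add atoms: none
Why: Reductive cleavage of the exocyclic imide carbonyl by LiBH4 gives the 1,3-diol without touching either stereocentre and frees the auxiliary for reuse.

Step 13
Reactants: 18 (1R,2S)-diol
Product: 20 [(2R,3S)-6-(benzyloxy)-2-[4-(benzyloxy)phenyl]-4-bromo-2,3-dihydro-1-benzofuran-3-yl]methanol, via free phenol diol 19 (not isolated)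
Conditions: methanolic HCl (0.5 equiv), MeOH/CH2Cl2, 0 to 40 °C
Reagents that add atoms: none
Why: Acid removes the MOM group and ionises the 4-benzyloxybenzylic alcohol (SN1), and five-membered ring closure by the ortho phenol oxygen gives the favoured 2,3-trans ring, so the untouched C3 centre from the aldol fixes C2 as R.

### (2S) monomer for unit B (steps 14–18)

Step 14
Reactants: 12 [4-(benzyloxy)-2-bromo-6-(methoxymethoxy)phenyl]acetic pivalic anhydride (second portion); 21 (S)-4-benzyl-1,3-oxazolidin-2-one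
Product: 22 (S)-4-benzyl-3-{[4-(benzyloxy)-2-bromo-6-(methoxymethoxy)phenyl]acetyl}-1,3-oxazolidin-2-one
Conditions: 21, LiCl, Et3N, THF, −20 °C to rt
Reagents that add atoms: none
Why: Same N-acylation by the mixed anhydride as in step 10, now with the antipodal auxiliary.

Step 15
Reactants: 22 (S)-N-(arylacetyl)oxazolidinone; 15 4-(benzyloxy)benzaldehyde
Product: 24 (4S)-4-benzyl-3-{(2S,3S)-2-[4-(benzyloxy)-2-bromo-6-(methoxymethoxy)phenyl]-3-[4-(benzyloxy)phenyl]-3-hydroxypropanoyl}-1,3-oxazolidin-2-one, via boron enolate 23 (not isolated)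
Conditions: Bu2BOTf, iPr2NEt, CH2Cl2, −78 to 0 °C; then 15, −78 to 0 °C; pH 7 buffer, MeOH, H2O2
Reagents that add atoms: none
Why: Evans syn aldol reaction through the Z boron enolate and a Zimmerman–Traxler chair, the (S)-auxiliary now setting the α-carbon as S and the carbinol carbon as S.

Step 16
Reactants: 24 (2S,3S) syn aldol adduct
Product: 25 (1S,2R)-2-[4-(benzyloxy)-2-bromo-6-(methoxymethoxy)phenyl]-1-[4-(benzyloxy)phenyl]propane-1,3-diol
Conditions: LiBH4, THF/MeOH, 0 °C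
Reagents that add atoms: none
Why: Reductive removal of the auxiliary with LiBH4, stereocentres untouched.

Step 17
Reactants: 25 (1S,2R)-diol
Product: 27 [(2S,3R)-6-(benzyloxy)-2-[4-(benzyloxy)phenyl]-4-bromo-2,3-dihydro-1-benzofuran-3-yl]methanol, via free phenol diol 26 (not isolated)
Conditions: methanolic HCl (0.5 equiv), MeOH/CH2Cl2, 0 to 40 °C
Reagents that add atoms: none
Why: MOM loss and SN1 ring closure as in step 13, the C3 centre directing the 2,3-trans ring so that C2 becomes S.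

Step 18
Reactants: 27 (2S,3R)-bromo alcohol
Product: 28 tert-butyl{[(2S,3R)-6-(benzyloxy)-2-[4-(benzyloxy)phenyl]-4-bromo-2,3-dihydro-1-benzofuran-3-yl]methoxy}dimethylsilane (unit B bromide)
Conditions: TBSCl, imidazole, DMF, rt
Reagents that add atoms: tert-butyldimethylsilyl chloride CC(C)(C)[Si](C)(C)Cl
Why: Silylation of the primary alcohol removes the only acidic proton so that the aryl bromide can later be lithiated.

### Unit C bromide and unit A acid (steps 19–22)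

Step 19
Reactants: 20 (2R,3S)-bromo alcohol
Product: 29 tert-butyl{[(2R,3S)-6-(benzyloxy)-2-[4-(benzyloxy)phenyl]-4-bromo-2,3-dihydro-1-benzofuran-3-yl]methoxy}dimethylsilane (unit C bromide)
Conditions: TBSCl, imidazole, DMF, rt
Reagents that add atoms: tert-butyldimethylsilyl chloride CC(C)(C)[Si](C)(C)Cl
Why: Silyl protection of the primary alcohol as in step 18.

Step 20
Reactants: 15 4-(benzyloxy)benzaldehyde
Product: 30 1-(benzyloxy)-4-ethenylbenzene
Conditions: Ph3PCH3Br, KOtBu, THF, 0 °C to rt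
Reagents that add atoms: methyltriphenylphosphonium bromide C[P+](c1ccccc1)(c1ccccc1)c1ccccc1.[Br-]
Why: Wittig methylenation gives the styrene partner for the Heck reaction.

Step 21
Reactants: 20 (2R,3S)-bromo alcohol; 30 1-(benzyloxy)-4-ethenylbenzene
Product: 31 [(2R,3S)-6-(benzyloxy)-2-[4-(benzyloxy)phenyl]-4-{(E)-2-[4-(benzyloxy)phenyl]ethenyl}-2,3-dihydro-1-benzofuran-3-yl]methanol
Conditions: Pd(OAc)2 (5 mol%), P(o-tol)3 (12 mol%), Et3N, DMF, 100 °C
Reagents that add atoms: none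
Why: Mizoroki–Heck reaction of the aryl bromide (meta to both oxygens, so normally reactive), where syn insertion and syn β-hydride elimination give the E stilbene and the two stereocentres are not touched.

Step 22
Reactants: 31 unit A stilbene alcohol
Product: 33 (2R,3R)-6-(benzyloxy)-2-[4-(benzyloxy)phenyl]-4-{(E)-2-[4-(benzyloxy)phenyl]ethenyl}-2,3-dihydro-1-benzofuran-3-carboxylic acid, via aldehyde 32 (not isolated)
Conditions: Dess–Martin periodinane, CH2Cl2, 0 °C to rt; crude, then NaClO2, NaH2PO4, 2-methyl-2-butene, t-BuOH/H2O, rt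
Reagents that add atoms: sodium chlorite [Na+].[O-]Cl=O
Why: Dess–Martin oxidation followed by Pinnick oxidation under buffered conditions with a hypochlorite scavenger spares the stilbene, and C2 is untouched (C3 is erased in the next step anyway).

### Assembly (steps 23–30)

Step 23
Reactants: 33 unit A acid; 28 unit B bromide (2 equiv)
Product: 37 dimer silyl ether (unit A C3 bonded to C4 of unit B; A 2R,3R; B 2S,3R), via N-hydroxyphthalimide ester 34 (not isolated), via aryllithium 35 (not isolated), via arylzinc chloride 36 (not isolated)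
Conditions: 33, N-hydroxyphthalimide, N,N'-diisopropylcarbodiimide, CH2Cl2, rt (no amine base), solvent switch; 28, n-BuLi, THF, −78 °C, then ZnCl2, to rt; NiCl2·(MeOCH2CH2OMe) (20 mol%), 4,4'-di-tert-butyl-2,2'-bipyridine (40 mol%), THF/DMF, rt
Reagents that add atoms: none
Why: Nickel-catalysed decarboxylative Negishi-type arylation of a redox-active ester, in which loss of CO2 gives a planar benzylic C3 radical that is captured by aryl–nickel anti to the C2 aryl group, so the new C3–aryl bond is trans (2R,3R) while C2 and unit B keep their configuration.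

Step 24
Reactants: 37 dimer silyl ether
Product: 38 dimer alcohol (hydroxymethyl at C3 of unit B; B 2S,3R)
Conditions: TBAF, THF, 0 °C to rt
Reagents that add atoms: none
Why: Fluoride desilylation of the primary TBS ether; benzyl ethers and stereocentres are inert.

Step 25
Reactants: 38 dimer alcohol
Product: 40 dimer acid (carboxylic acid at C3 of unit B; B 2S,3S), via aldehyde 39 (not isolated)
Conditions: Dess–Martin periodinane, CH2Cl2, 0 °C to rt; crude, then NaClO2, NaH2PO4, 2-methyl-2-butene, t-BuOH/H2O, rt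
Reagents that add atoms: sodium chlorite [Na+].[O-]Cl=O
Why: Dess–Martin then Pinnick oxidation as in step 22, with no change at any retained stereocentre.

Step 26
Reactants: 40 dimer acid; 29 unit C bromide (2 equiv)
Product: 44 trimer silyl ether (unit B C3 bonded to C4 of unit C; A 2R,3R; B 2S,3S; C 2R,3S), via N-hydroxyphthalimide ester 41 (not isolated), via aryllithium 42 (not isolated), via arylzinc chloride 43 (not isolated)
Conditions: 40, N-hydroxyphthalimide, N,N'-diisopropylcarbodiimide, CH2Cl2, rt, solvent switch; 29, n-BuLi, THF, −78 °C, then ZnCl2, to rt; NiCl2·(MeOCH2CH2OMe) (20 mol%), 4,4'-di-tert-butyl-2,2'-bipyridine (40 mol%), THF/DMF, rt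
Reagents that add atoms: none
Why: Second nickel-catalysed decarboxylative arylation, where the C3 radical of unit B is arylated anti to its C2 aryl group, giving the 2,3-trans (2S,3S) unit B.

Step 27
Reactants: 44 trimer silyl ether
Product: 45 trimer alcohol (hydroxymethyl at C3 of unit C; C 2R,3S)
Conditions: TBAF, THF, 0 °C to rt
Reagents that add atoms: none
Why: Fluoride desilylation of the primary TBS ether.

Step 28
Reactants: 45 trimer alcohol
Product: 47 trimer acid (carboxylic acid at C3 of unit C; C 2R,3R), via aldehyde 46 (not isolated)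
Conditions: Dess–Martin periodinane, CH2Cl2, 0 °C to rt; crude, then NaClO2, NaH2PO4, 2-methyl-2-butene, t-BuOH/H2O, rt
Reagents that add atoms: sodium chlorite [Na+].[O-]Cl=O
Why: Dess–Martin then Pinnick oxidation as in step 22.

Step 29
Reactants: 47 trimer acid; 3 1,3-bis(benzyloxy)-5-bromobenzene (3 equiv)
Product: 51 nona-O-benzylmiyabenol A, via N-hydroxyphthalimide ester 48 (not isolated), via aryllithium 49 (not isolated), via arylzinc chloride 50 (not isolated)
Conditions: 47, N-hydroxyphthalimide, N,N'-diisopropylcarbodiimide, CH2Cl2, rt, solvent switch; 3, n-BuLi, THF, −78 °C, then ZnCl2, to rt; NiCl2·(MeOCH2CH2OMe) (20 mol%), 4,4'-di-tert-butyl-2,2'-bipyridine (40 mol%), THF/DMF, rt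
Reagents that add atoms: none
Why: Third nickel-catalysed decarboxylative arylation, now with an unhindered arylzinc, putting ring D on C3 of unit C trans to its C2 aryl group (2R,3R).

Step 30
Reactants: 51 nona-O-benzylmiyabenol A
Product: 52 miyabenol A
Conditions: BCl3 (excess), pentamethylbenzene (excess), CH2Cl2, −78 °C; then MeOH
Reagents that add atoms: none
Why: Lewis-acid debenzylation with a non-basic cation scavenger at −78 °C removes the nine benzyl groups as benzylpentamethylbenzene, conditions cold and brief enough to leave the dihydrobenzofurans and the E stilbene intact, and no stereocentre is touched.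

## Compound list

1 | 1-bromo-3,5-dimethoxybenzene | COc1cc(Br)cc(OC)c1 | starting material
2 | 5-bromobenzene-1,3-diol | Oc1cc(O)cc(Br)c1 | intermediate
3 | 1,3-bis(benzyloxy)-5-bromobenzene | Brc1cc(OCc2ccccc2)cc(OCc2ccccc2)c1 | intermediate
4 | N-[2,4-bis(benzyloxy)-6-bromobenzylidene]-N-methylmethanaminium chloride (aryl iminium chloride, not isolated) | C[N+](C)=Cc1c(Br)cc(OCc2ccccc2)cc1OCc1ccccc1.[Cl-] | intermediate
5 | 2,4-bis(benzyloxy)-6-bromobenzaldehyde | O=Cc1c(Br)cc(OCc2ccccc2)cc1OCc1ccccc1 | intermediate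
6 | 4-(benzyloxy)-2-bromo-6-hydroxybenzaldehyde | O=Cc1c(Br)cc(OCc2ccccc2)cc1O | intermediate
7 | 4-(benzyloxy)-2-bromo-6-(methoxymethoxy)benzaldehyde | O=Cc1c(Br)cc(OCc2ccccc2)cc1OCOC | intermediate
8 | 5-(benzyloxy)-1-bromo-2-ethenyl-3-(methoxymethoxy)benzene | C=Cc1c(Br)cc(OCc2ccccc2)cc1OCOC | intermediate
9 | 9-{2-[4-(benzyloxy)-2-bromo-6-(methoxymethoxy)phenyl]ethyl}-9-borabicyclo[3.3.1]nonane (not isolated) | COCOc1cc(OCc2ccccc2)cc(Br)c1CCB1C2CCCC1CCC2 | intermediate
10 | 2-[4-(benzyloxy)-2-bromo-6-(methoxymethoxy)phenyl]ethan-1-ol | OCCc1c(Br)cc(OCc2ccccc2)cc1OCOC | intermediate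
11 | [4-(benzyloxy)-2-bromo-6-(methoxymethoxy)phenyl]acetic acid | OC(=O)Cc1c(Br)cc(OCc2ccccc2)cc1OCOC | intermediate
12 | [4-(benzyloxy)-2-bromo-6-(methoxymethoxy)phenyl]acetic pivalic anhydride (crude, used at once) | CC(C)(C)C(=O)OC(=O)Cc1c(Br)cc(OCc2ccccc2)cc1OCOC | intermediate
13 | (R)-4-benzyl-1,3-oxazolidin-2-one | O=C1N[C@H](Cc2ccccc2)CO1 | starting material
14 | (R)-4-benzyl-3-{[4-(benzyloxy)-2-bromo-6-(methoxymethoxy)phenyl]acetyl}-1,3-oxazolidin-2-one | O=C(Cc1c(Br)cc(OCc2ccccc2)cc1OCOC)N1[C@H](Cc2ccccc2)COC1=O | intermediate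
15 | 4-(benzyloxy)benzaldehyde | O=Cc1ccc(OCc2ccccc2)cc1 | starting material
16 | (Z)-dibutylboron enolate of 14 (not isolated) | CCCCB(CCCC)O/C(=C\c1c(Br)cc(OCc2ccccc2)cc1OCOC)N1[C@H](Cc2ccccc2)COC1=O | intermediate
17 | (4R)-4-benzyl-3-{(2R,3R)-2-[4-(benzyloxy)-2-bromo-6-(methoxymethoxy)phenyl]-3-[4-(benzyloxy)phenyl]-3-hydroxypropanoyl}-1,3-oxazolidin-2-one | O=C([C@H](c1c(Br)cc(OCc2ccccc2)cc1OCOC)[C@@H](O)c1ccc(OCc2ccccc2)cc1)N1[C@H](Cc2ccccc2)COC1=O | intermediate
18 | (1R,2S)-2-[4-(benzyloxy)-2-bromo-6-(methoxymethoxy)phenyl]-1-[4-(benzyloxy)phenyl]propane-1,3-diol | OC[C@H](c1c(Br)cc(OCc2ccccc2)cc1OCOC)[C@@H](O)c1ccc(OCc2ccccc2)cc1 | intermediate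
19 | (1R,2S)-2-[4-(benzyloxy)-2-bromo-6-hydroxyphenyl]-1-[4-(benzyloxy)phenyl]propane-1,3-diol (not isolated) | OC[C@H](c1c(Br)cc(OCc2ccccc2)cc1O)[C@@H](O)c1ccc(OCc2ccccc2)cc1 | intermediate
20 | [(2R,3S)-6-(benzyloxy)-2-[4-(benzyloxy)phenyl]-4-bromo-2,3-dihydro-1-benzofuran-3-yl]methanol (2,3-trans) | OC[C@@H]1c2c(Br)cc(OCc3ccccc3)cc2O[C@H]1c1ccc(OCc2ccccc2)cc1 | intermediate
21 | (S)-4-benzyl-1,3-oxazolidin-2-one | O=C1N[C@@H](Cc2ccccc2)CO1 | starting material
22 | (S)-4-benzyl-3-{[4-(benzyloxy)-2-bromo-6-(methoxymethoxy)phenyl]acetyl}-1,3-oxazolidin-2-one | O=C(Cc1c(Br)cc(OCc2ccccc2)cc1OCOC)N1[C@@H](Cc2ccccc2)COC1=O | intermediate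
23 | (Z)-dibutylboron enolate of 22 (not isolated) | CCCCB(CCCC)O/C(=C\c1c(Br)cc(OCc2ccccc2)cc1OCOC)N1[C@@H](Cc2ccccc2)COC1=O | intermediate
24 | (4S)-4-benzyl-3-{(2S,3S)-2-[4-(benzyloxy)-2-bromo-6-(methoxymethoxy)phenyl]-3-[4-(benzyloxy)phenyl]-3-hydroxypropanoyl}-1,3-oxazolidin-2-one | O=C([C@@H](c1c(Br)cc(OCc2ccccc2)cc1OCOC)[C@H](O)c1ccc(OCc2ccccc2)cc1)N1[C@@H](Cc2ccccc2)COC1=O | intermediate
25 | (1S,2R)-2-[4-(benzyloxy)-2-bromo-6-(methoxymethoxy)phenyl]-1-[4-(benzyloxy)phenyl]propane-1,3-diol | OC[C@@H](c1c(Br)cc(OCc2ccccc2)cc1OCOC)[C@H](O)c1ccc(OCc2ccccc2)cc1 | intermediate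
26 | (1S,2R)-2-[4-(benzyloxy)-2-bromo-6-hydroxyphenyl]-1-[4-(benzyloxy)phenyl]propane-1,3-diol (not isolated) | OC[C@@H](c1c(Br)cc(OCc2ccccc2)cc1O)[C@H](O)c1ccc(OCc2ccccc2)cc1 | intermediate
27 | [(2S,3R)-6-(benzyloxy)-2-[4-(benzyloxy)phenyl]-4-bromo-2,3-dihydro-1-benzofuran-3-yl]methanol (2,3-trans) | OC[C@H]1c2c(Br)cc(OCc3ccccc3)cc2O[C@@H]1c1ccc(OCc2ccccc2)cc1 | intermediate
28 | tert-butyl{[(2S,3R)-6-(benzyloxy)-2-[4-(benzyloxy)phenyl]-4-bromo-2,3-dihydro-1-benzofuran-3-yl]methoxy}dimethylsilane (unit B bromide) | CC(C)(C)[Si](C)(C)OC[C@H]1c2c(Br)cc(OCc3ccccc3)cc2O[C@@H]1c1ccc(OCc2ccccc2)cc1 | intermediate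
29 | tert-butyl{[(2R,3S)-6-(benzyloxy)-2-[4-(benzyloxy)phenyl]-4-bromo-2,3-dihydro-1-benzofuran-3-yl]methoxy}dimethylsilane (unit C bromide) | CC(C)(C)[Si](C)(C)OC[C@@H]1c2c(Br)cc(OCc3ccccc3)cc2O[C@H]1c1ccc(OCc2ccccc2)cc1 | intermediate
30 | 1-(benzyloxy)-4-ethenylbenzene | C=Cc1ccc(OCc2ccccc2)cc1 | intermediate
31 | [(2R,3S)-6-(benzyloxy)-2-[4-(benzyloxy)phenyl]-4-{(E)-2-[4-(benzyloxy)phenyl]ethenyl}-2,3-dihydro-1-benzofuran-3-yl]methanol | OC[C@@H]1c2c(/C=C/c3ccc(OCc4ccccc4)cc3)cc(OCc3ccccc3)cc2O[C@H]1c1ccc(OCc2ccccc2)cc1 | intermediate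
32 | (2R,3R)-6-(benzyloxy)-2-[4-(benzyloxy)phenyl]-4-{(E)-2-[4-(benzyloxy)phenyl]ethenyl}-2,3-dihydro-1-benzofuran-3-carbaldehyde (not isolated) | O=C[C@@H]1c2c(/C=C/c3ccc(OCc4ccccc4)cc3)cc(OCc3ccccc3)cc2O[C@H]1c1ccc(OCc2ccccc2)cc1 | intermediate
33 | (2R,3R)-6-(benzyloxy)-2-[4-(benzyloxy)phenyl]-4-{(E)-2-[4-(benzyloxy)phenyl]ethenyl}-2,3-dihydro-1-benzofuran-3-carboxylic acid (unit A acid) | OC(=O)[C@@H]1c2c(/C=C/c3ccc(OCc4ccccc4)cc3)cc(OCc3ccccc3)cc2O[C@H]1c1ccc(OCc2ccccc2)cc1 | intermediate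
34 | 1,3-dioxoisoindolin-2-yl ester of 33 (not isolated) | O=C(ON1C(=O)c2ccccc2C1=O)[C@@H]1c2c(/C=C/c3ccc(OCc4ccccc4)cc3)cc(OCc3ccccc3)cc2O[C@H]1c1ccc(OCc2ccccc2)cc1 | intermediate
35 | {(2S,3R)-6-(benzyloxy)-2-[4-(benzyloxy)phenyl]-3-[(tert-butyldimethylsilyloxy)methyl]-2,3-dihydro-1-benzofuran-4-yl}lithium (not isolated) | CC(C)(C)[Si](C)(C)OC[C@H]1c2c([Li])cc(OCc3ccccc3)cc2O[C@@H]1c1ccc(OCc2ccccc2)cc1 | intermediate
36 | chloro{(2S,3R)-6-(benzyloxy)-2-[4-(benzyloxy)phenyl]-3-[(tert-butyldimethylsilyloxy)methyl]-2,3-dihydro-1-benzofuran-4-yl}zinc (not isolated) | CC(C)(C)[Si](C)(C)OC[C@H]1c2c([Zn]Cl)cc(OCc3ccccc3)cc2O[C@@H]1c1ccc(OCc2ccccc2)cc1 | intermediate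
37 | dimer silyl ether: C3 of unit A [(2R,3R)-6-(benzyloxy)-2-Ar-4-{(E)-2-Ar-ethenyl}-2,3-dihydro-1-benzofuran-3-yl] bonded to C4 of unit B [(2S,3R)-6-(benzyloxy)-2-Ar-3-(TBS-oxymethyl)-2,3-dihydro-1-benzofuran] | c1ccccc1COc1ccc(/C=C/c2cc(OCc3ccccc3)cc3c2[C@@H](c2cc(OCc4ccccc4)cc4c2[C@H](CO[Si](C)(C)C(C)(C)C)[C@@H](c2ccc(OCc5ccccc5)cc2)O4)[C@H](c2ccc(OCc4ccccc4)cc2)O3)cc1 | intermediate
38 | dimer alcohol: as 37 with CH2OH at C3 of unit B (B 2S,3R) | c1ccccc1COc1ccc(/C=C/c2cc(OCc3ccccc3)cc3c2[C@@H](c2cc(OCc4ccccc4)cc4c2[C@H](CO)[C@@H](c2ccc(OCc5ccccc5)cc2)O4)[C@H](c2ccc(OCc4ccccc4)cc2)O3)cc1 | intermediate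
39 | dimer aldehyde: as 37 with CHO at C3 of unit B (B 2S,3S; not isolated) | c1ccccc1COc1ccc(/C=C/c2cc(OCc3ccccc3)cc3c2[C@@H](c2cc(OCc4ccccc4)cc4c2[C@H](C=O)[C@@H](c2ccc(OCc5ccccc5)cc2)O4)[C@H](c2ccc(OCc4ccccc4)cc2)O3)cc1 | intermediate
40 | dimer acid: as 37 with CO2H at C3 of unit B (B 2S,3S) | c1ccccc1COc1ccc(/C=C/c2cc(OCc3ccccc3)cc3c2[C@@H](c2cc(OCc4ccccc4)cc4c2[C@H](C(O)=O)[C@@H](c2ccc(OCc5ccccc5)cc2)O4)[C@H](c2ccc(OCc4ccccc4)cc2)O3)cc1 | intermediate
41 | 1,3-dioxoisoindolin-2-yl ester of 40 (not isolated) | c1ccccc1COc1ccc(/C=C/c2cc(OCc3ccccc3)cc3c2[C@@H](c2cc(OCc4ccccc4)cc4c2[C@H](C(=O)ON5C(=O)c6ccccc6C5=O)[C@@H](c2ccc(OCc5ccccc5)cc2)O4)[C@H](c2ccc(OCc4ccccc4)cc2)O3)cc1 | intermediate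
42 | {(2R,3S)-6-(benzyloxy)-2-[4-(benzyloxy)phenyl]-3-[(tert-butyldimethylsilyloxy)methyl]-2,3-dihydro-1-benzofuran-4-yl}lithium (not isolated) | CC(C)(C)[Si](C)(C)OC[C@@H]1c2c([Li])cc(OCc3ccccc3)cc2O[C@H]1c1ccc(OCc2ccccc2)cc1 | intermediate
43 | chloro{(2R,3S)-6-(benzyloxy)-2-[4-(benzyloxy)phenyl]-3-[(tert-butyldimethylsilyloxy)methyl]-2,3-dihydro-1-benzofuran-4-yl}zinc (not isolated) | CC(C)(C)[Si](C)(C)OC[C@@H]1c2c([Zn]Cl)cc(OCc3ccccc3)cc2O[C@H]1c1ccc(OCc2ccccc2)cc1 | intermediate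
44 | trimer silyl ether: unit A (2R,3R) C3 to C4 of unit B (2S,3S); unit B C3 to C4 of unit C [(2R,3S)-6-(benzyloxy)-2-Ar-3-(TBS-oxymethyl)-2,3-dihydro-1-benzofuran] | c1ccccc1COc1ccc(/C=C/c2cc(OCc3ccccc3)cc3c2[C@@H](c2cc(OCc4ccccc4)cc4c2[C@H](c2cc(OCc5ccccc5)cc5c2[C@@H](CO[Si](C)(C)C(C)(C)C)[C@H](c2ccc(OCc6ccccc6)cc2)O5)[C@@H](c2ccc(OCc5ccccc5)cc2)O4)[C@H](c2ccc(OCc4ccccc4)cc2)O3)cc1 | intermediate
45 | trimer alcohol: as 44 with CH2OH at C3 of unit C (C 2R,3S) | c1ccccc1COc1ccc(/C=C/c2cc(OCc3ccccc3)cc3c2[C@@H](c2cc(OCc4ccccc4)cc4c2[C@H](c2cc(OCc5ccccc5)cc5c2[C@@H](CO)[C@H](c2ccc(OCc6ccccc6)cc2)O5)[C@@H](c2ccc(OCc5ccccc5)cc2)O4)[C@H](c2ccc(OCc4ccccc4)cc2)O3)cc1 | intermediate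
46 | trimer aldehyde: as 44 with CHO at C3 of unit C (C 2R,3R; not isolated) | c1ccccc1COc1ccc(/C=C/c2cc(OCc3ccccc3)cc3c2[C@@H](c2cc(OCc4ccccc4)cc4c2[C@H](c2cc(OCc5ccccc5)cc5c2[C@@H](C=O)[C@H](c2ccc(OCc6ccccc6)cc2)O5)[C@@H](c2ccc(OCc5ccccc5)cc2)O4)[C@H](c2ccc(OCc4ccccc4)cc2)O3)cc1 | intermediate
47 | trimer acid: as 44 with CO2H at C3 of unit C (C 2R,3R) | c1ccccc1COc1ccc(/C=C/c2cc(OCc3ccccc3)cc3c2[C@@H](c2cc(OCc4ccccc4)cc4c2[C@H](c2cc(OCc5ccccc5)cc5c2[C@@H](C(O)=O)[C@H](c2ccc(OCc6ccccc6)cc2)O5)[C@@H](c2ccc(OCc5ccccc5)cc2)O4)[C@H](c2ccc(OCc4ccccc4)cc2)O3)cc1 | intermediate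
48 | 1,3-dioxoisoindolin-2-yl ester of 47 (not isolated) | c1ccccc1COc1ccc(/C=C/c2cc(OCc3ccccc3)cc3c2[C@@H](c2cc(OCc4ccccc4)cc4c2[C@H](c2cc(OCc5ccccc5)cc5c2[C@@H](C(=O)ON6C(=O)c7ccccc7C6=O)[C@H](c2ccc(OCc6ccccc6)cc2)O5)[C@@H](c2ccc(OCc5ccccc5)cc2)O4)[C@H](c2ccc(OCc4ccccc4)cc2)O3)cc1 | intermediate
49 | [3,5-bis(benzyloxy)phenyl]lithium (not isolated) | [Li]c1cc(OCc2ccccc2)cc(OCc2ccccc2)c1 | intermediate
50 | [3,5-bis(benzyloxy)phenyl](chloro)zinc (not isolated) | Cl[Zn]c1cc(OCc2ccccc2)cc(OCc2ccccc2)c1 | intermediate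
51 | nona-O-benzylmiyabenol A (units A 2R,3R; B 2S,3S; C 2R,3R; E alkene) | c1ccccc1COc1ccc(/C=C/c2cc(OCc3ccccc3)cc3c2[C@@H](c2cc(OCc4ccccc4)cc4c2[C@H](c2cc(OCc5ccccc5)cc5c2[C@@H](c2cc(OCc6ccccc6)cc(OCc6ccccc6)c2)[C@H](c2ccc(OCc6ccccc6)cc2)O5)[C@@H](c2ccc(OCc5ccccc5)cc2)O4)[C@H](c2ccc(OCc4ccccc4)cc2)O3)cc1 | intermediate
52 | miyabenol A | Oc1ccc(/C=C/c2cc(O)cc3c2[C@@H](c2cc(O)cc4c2[C@H](c2cc(O)cc5c2[C@@H](c2cc(O)cc(O)c2)[C@H](c2ccc(O)cc2)O5)[C@@H](c2ccc(O)cc2)O4)[C@H](c2ccc(O)cc2)O3)cc1 | target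

## Summary

Total step count: 30.

Longest linear sequence: 23 steps (steps 1–13, then 21–30).

Steps most likely to fail:

Step 11 (and its mirror, step 15). The boron enolate of the doubly ortho-substituted arylacetyl imide may be too hindered to add cleanly. The fallback takes the absolute configuration from a resolution instead of the auxiliary. It sets out from 11: esterification (MeI, K2CO3, DMF) gives methyl [4-(benzyloxy)-2-bromo-6-(methoxymethoxy)phenyl]acetate F1. LiN(iPr)2 (THF, −78 °C) gives its small, more reactive lithium enolate F2, which adds to 15 to give the racemic β-hydroxy ester F3 as a syn/anti mixture; both diastereomers are usable because the carbinol centre is ionised later. LiBH4 gives the racemic diol F4, and methanolic HCl as in step 13 closes the ring to the racemic trans alcohol, a 1:1 mixture of 20 and 27. Preparative chiral supercritical-fluid chromatography separates them, and the route is re-entered at 20 and at 27; both antipodes are needed anyway.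

Step 23 (the same reaction type recurs in steps 26 and 29). The nickel-catalysed coupling of a hindered secondary benzylic radical with an ortho-substituted arylzinc may give low yield or poor trans selectivity. The fallback sets out from 33 through the same ester 34 and avoids a transition-metal sp3–sp2 coupling. Copper-catalysed decarboxylative borylation of 34 (B2pin2, Cu(acac)2, LiOH·H2O, MgCl2, dioxane/DMF, rt) gives the trans (2R,3R) C3 pinacol boronate F5, boron entering anti to the C2 aryl group. Aryllithium 35 (from 28, n-BuLi, THF, −78 °C) adds to F5 to give the lithium boronate complex F6. N-Bromosuccinimide at −78 °C brominates the 3,5-dioxygenated aryl ring of F6, which triggers a stereoretentive 1,2-shift of C3 from boron to the aryl carbon and loss of the boron group. The route is re-entered at 37.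

Step 30. BCl3 may open a dihydrobenzofuran at C2 or let the stilbene add to a C2 cation. The fallback removes the benzyl groups without any Lewis or Brønsted acid and sets out from 51. PdCl2 (cat.), Et3SiH and Et3N in CH2Cl2 at rt transfer hydride to each benzyl group (released as toluene) and leave the nonakis(triethylsilyl) ether F7. TBAF buffered with AcOH (THF, 0 °C) then frees the nine phenols and the route is re-entered at 52.

## Further compounds

F1 | step 11 | methyl [4-(benzyloxy)-2-bromo-6-(methoxymethoxy)phenyl]acetate | COC(=O)Cc1c(Br)cc(OCc2ccccc2)cc1OCOC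
F2 | step 11 | lithium enolate of F1 (not isolated) | [Li+].COC([O-])=Cc1c(Br)cc(OCc2ccccc2)cc1OCOC
F3 | step 11 | methyl 2-[4-(benzyloxy)-2-bromo-6-(methoxymethoxy)phenyl]-3-[4-(benzyloxy)phenyl]-3-hydroxypropanoate (racemic, syn/anti mixture) | COC(=O)C(c1c(Br)cc(OCc2ccccc2)cc1OCOC)C(O)c1ccc(OCc2ccccc2)cc1
F4 | step 11 | 2-[4-(benzyloxy)-2-bromo-6-(methoxymethoxy)phenyl]-1-[4-(benzyloxy)phenyl]propane-1,3-diol (racemic, both diastereomers) | OCC(c1c(Br)cc(OCc2ccccc2)cc1OCOC)C(O)c1ccc(OCc2ccccc2)cc1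
F5 | step 23 | 2-[(2R,3R)-6-(benzyloxy)-2-[4-(benzyloxy)phenyl]-4-{(E)-2-[4-(benzyloxy)phenyl]ethenyl}-2,3-dihydro-1-benzofuran-3-yl]-4,4,5,5-tetramethyl-1,3,2-dioxaborolane | CC1(C)OB(OC1(C)C)[C@@H]1c2c(/C=C/c3ccc(OCc4ccccc4)cc3)cc(OCc3ccccc3)cc2O[C@H]1c1ccc(OCc2ccccc2)cc1
F6 | step 23 | lithium boronate complex of F5 with the C4 aryl group of 35 (not isolated) | [Li+].CC(C)(C)[Si](C)(C)OC[C@H]1c2c([B-]3(OC(C)(C)C(C)(C)O3)[C@@H]3c4c(/C=C/c5ccc(OCc6ccccc6)cc5)cc(OCc5ccccc5)cc4O[C@H]3c3ccc(OCc4ccccc4)cc3)cc(OCc3ccccc3)cc2O[C@@H]1c1ccc(OCc2ccccc2)cc1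
F7 | step 30 | nonakis-O-(triethylsilyl)miyabenol A | CC[Si](CC)(CC)Oc1ccc(/C=C/c2cc(O[Si](CC)(CC)CC)cc3c2[C@@H](c2cc(O[Si](CC)(CC)CC)cc4c2[C@H](c2cc(O[Si](CC)(CC)CC)cc5c2[C@@H](c2cc(O[Si](CC)(CC)CC)cc(O[Si](CC)(CC)CC)c2)[C@H](c2ccc(O[Si](CC)(CC)CC)cc2)O5)[C@@H](c2ccc(O[Si](CC)(CC)CC)cc2)O4)[C@H](c2ccc(O[Si](CC)(CC)CC)cc2)O3)cc1
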